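Compound numbers refer to the steps and the compound list below.

## Analysis of the target

- The target 22 is a 2H-chromene. Benzene ring A is fused to pyran ring B (O1, C2, C3, C4, C4a, C8a), C2 carries two methyl groups, and C3=C4 is a double bond conjugated with ring A.
- Ring A is pentasubstituted: O1 on C8a, a free hydroxyl on C5, the 3-oxo-3-phenylpropanoyl chain on C6 and a methoxy group on C7. Only C8 carries hydrogen.
- The three ring oxygens are those of a phloroglucinol, but each is in a different guise (cyclic ether, free phenol, methyl ether), and the acyl chain sits between two of them.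
- There is no stereocentre and the only non-aromatic double bond is endocyclic, so no stereochemical problem arises. The β-diketone should rest largely as an enol, and the C5 hydroxyl is hydrogen-bonded to the C6 carbonyl.
- Sensitive points are the electron-rich, styrene-like C3=C4 bond (acid, electrophiles, hydrogenation), the o-hydroxyaryl β-diketone (acid-induced cyclodehydration to a flavone, retro-Claisen cleavage) and the electron-rich arene (oxidants, halogenating agents).
- The difficulties are to tell three phenolic oxygens apart, to place carbon at C6 and not at C8, to form the chromene without strong acid, and to handle the diketone next to a free phenol at the end.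
- The plan rests on one feature of ring B: C2 is quaternary and bonded to O1. A 2,2-dimethylbenzofuran-3(2H)-one therefore already holds O1, C2 and C3 and lacks only C4 between the carbonyl carbon and ring A. Inserting that carbon enlarges the five-membered ring to the pyranone, and because C2 has no hydrogen the resulting ketone can be converted only into the C3=C4 alkene.

## Retrosynthetic reasoning

**22 from 21.** The last disconnection cuts no skeletal bond: the C5 hydroxyl of 22 is traced back to the methoxymethyl ether 21. The phenol is released last because, next to a carbinol or aldehyde at C6, it would interfere with the carbon–carbon bond formation. The forward step must cleave an aryl acetal without touching the C3=C4 bond and without closing the freed phenol onto the diketone.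

**21 from 17 and 18.** The bond between the CH2 group and the carbonyl carbon attached to C6 is cut, and that carbonyl is taken down to the carbinol 20. This is the one bond of the chain that enolate chemistry can make with a partner that cannot enolise: aldehyde 17 has no α-hydrogen, and acetophenone 18 gives a single enolate, 19. Attaching a complete three-carbon acyl unit to C6 directly would need electrophilic acylation of a position flanked by two oxygens, in competition with C8. The forward sequence has to add 19 to a hindered, electron-rich aldehyde and then oxidise 20 without over-oxidising the 1,3-dicarbonyl product.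

**17 from 14.** The C6–CHO bond is cut, with the free phenol 16 as the intermediate stage. Of the two ring positions that still bear hydrogen, only C6 is ortho to the C5 hydroxyl. A phenol-directed ortho-formylation, running through the hydroxymethyl stage 15, therefore decides C6 against C8 by structure and not by subtle electronic bias. The phenol is then capped to give 17.

**14 from 10.** The C3=C4 double bond is traced to the C3 alcohol 11 (through its mesylate 12) and this to ketone 10. The silyl ether is kept until the alkene 13 is in place. C2 carries no hydrogen, so elimination can only use the benzylic C4–H and the position of the alkene is not in question. A base-induced elimination is preferred because an acid-induced one would create a cation next to the quaternary centre.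

**10 from 6 and 7 (the central disconnection).** C4 is excised from ring B: the bonds C4–C4a and C3–C4 are cut and C3 is reconnected to C4a. This leads to coumaranone 6, and the excised carbon is supplied by Me3SiCHN2 (7).
- Gain: the construction of a pyran ring with a quaternary ether carbon becomes the simpler problem of a five-membered aryl ketone, whose O1–C2 bond and gem-dimethyl group come from an α-bromoisobutyryl unit.
- Forward course: Lewis-acid-promoted addition gives adduct 8, a 1,2-shift with loss of N2 gives the silyl ketone 9, and protodesilylation gives 10.
- Requirement: the reaction must stop after a single insertion. The direction of migration is not critical: if the quaternary carbon moved instead, the carbonyl would lie at C4, and the same reduction and elimination would converge on 13.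

**6 from 4.** The silyl group and then the methyl group are removed, through 5. The two hydroxyls of 4 differ in their relation to the carbonyl. The C6 hydroxyl is para to it, unhindered and the more acidic; the C4 hydroxyl is peri to it and hydrogen-bonded. Methylation therefore comes first, and the remaining phenol is silylated.

**4 from 1 and 2.** The O1–C2 ether bond is cut to give bromoketone 3, and the aryl–carbonyl bond is cut to give phloroglucinol 1 and acid bromide 2. Because 1 is threefold symmetric, acylation can give only one ketone. Because the two ortho hydroxyls of 3 are equivalent, ring closure can give only one coumaranone. All decisions about the three oxygens are thereby postponed to the stage where the carbonyl tells them apart.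

## Alternatives that were turned down

**Alternative 1:** The 1,3-diketone is replaced by a 3-aryl-5-phenylisoxazole, which is cut across the heterocycle into a nitrile oxide on C6 and an alkyne.
- Forward key step: oxime A2, made from aldehyde 17, would be chlorinated with NCS and dehydrochlorinated with Et3N to nitrile oxide A3. This adds to phenylacetylene A4 to give isoxazole A1, forming the bond between the future aryl-bound carbonyl carbon and the future CH2 carbon together with the O–C(Ph) bond. Reductive N–O cleavage (Mo(CO)6, wet MeCN) and hydrolysis would then lead to 21.
- For it: the cycloaddition is irreversible and regioselective with a terminal alkyne, a nitrile oxide with two ortho substituents dimerises slowly, and the diketone travels in a form that can neither fragment nor close to a flavone.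
- Against it: NCS is an electrophilic chlorine source and would meet the electron-rich C3=C4 bond and the free C8–H of a trioxygenated ring. Unmasking costs two further operations, one of them an acidic hydrolysis. The plan is silent about ring B, which must come from elsewhere.
- Comparison: on the reliability of the carbon–carbon bond formation it is stronger than the reversible aldol addition. The chosen route offers a shorter side-chain sequence (two operations from 17 to 21 instead of four) and a construction of the pyran ring.

**Alternative 2:** Ring B is cut at C3–C4 and O1–C2, back to 2,6-dihydroxy-4-methoxybenzaldehyde A6 and 2-methylprop-1-enylboronic acid A7.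
- Forward key step: with catalytic dibenzylamine the amine condenses with the aldehyde, the alkenyl group passes from boron to the activated aldehyde carbon (C3–C4), the amine is lost again, and oxygen closes onto the dimethyl-substituted carbon in a 6π electrocyclisation (O1–C2). The product is chromenol A5, the same compound as 14.
- For it: one catalytic operation, no protecting groups, a symmetric aldehyde without any regiochemical question, and a reaction type that is known for salicylaldehydes.
- Against it: the aldehyde carbon of A6 is deactivated by three donor oxygens, a β,β-disubstituted alkenylboronic acid transfers slowly and is prone to protodeboronation, and A6 itself has to be bought or made with its oxygens already differentiated.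
- Comparison: on step count and on precedent this alternative is clearly stronger, reaching 14 in one step where the chosen route needs eight. The chosen route offers in its place robust Friedel–Crafts and etherification chemistry on the cheapest arene to set O1, C2 and the carbonyl carbon, differentiation of the three oxygens by their relation to a carbonyl at every stage, and independence from a sluggish boron-to-carbon transfer onto a deactivated electrophile.

**Alternative 3:** The bonds C6–C(=O) and C(=O)–CH2 are cut at once, giving aryl iodide A9, carbon monoxide A10 and acetophenone 18.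
- Forward key step: under Pd(dba)2, Xantphos and Cs2CO3, oxidative addition of zerovalent palladium to A9, CO insertion and coupling with the enolate of 18 would give diketone A8, identical with 21. No ring is closed.
- For it: the whole chain arrives in one step at the correct oxidation level, without aldol addition or oxidation.
- Against it: A9 must be made regioselectively, and both electrophilic iodination and directed lithiation have to choose between C6 and C8, each flanked by two oxygens. Oxidative addition to an electron-rich iodide with two ortho substituents is slow. Direct, non-carbonylative α-arylation competes, and the β-diketonate product can bind palladium.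
- Comparison: it is one operation shorter at the side chain. The chosen route sets C6 unambiguously by phenol-directed formylation and uses no pressurised gas, and it also builds ring B, which this alternative does not address.

Key step: step 5

Remark: phloroglucinol is used anhydrous. All stereocentres formed on the way (in 8, 9, 11, 12 and 20) are racemic and are destroyed again, the target being achiral. Compounds 21 and 22 are written as diketones although they should exist largely as chelated enols.

## Route

Step 1
Reactants: 1 phloroglucinol (benzene-1,3,5-triol); 2 2-bromo-2-methylpropanoyl bromide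
Product: 3 2-bromo-2-methyl-1-(2,4,6-trihydroxyphenyl)propan-1-one
Conditions: AlCl3, PhNO2/CH2Cl2, 0 °C to rt; aq. HCl
Reagents that add atoms: none
Why: Friedel–Crafts C-acylation of a highly activated, threefold symmetric arene, so that only one monoketone can form and the acyl group deactivates the ring towards a second acylation. Any 4 formed already here by loss of HBr is carried into step 2.

Step 2
Reactants: 3 2-bromo-2-methyl-1-(2,4,6-trihydroxyphenyl)propan-1-one
Product: 4 4,6-dihydroxy-2,2-dimethylbenzofuran-3(2H)-one
Conditions: K2CO3, acetone, reflux, N2
Reagents that add atoms: none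
Why: Intramolecular Williamson-type etherification: the phenoxide ortho to the acyl group displaces bromide from the activated α-keto carbon in a 5-exo-tet closure, forming O1–C2. The two ortho hydroxyls are equivalent, so a single coumaranone results.

Step 3
Reactants: 4 4,6-dihydroxy-2,2-dimethylbenzofuran-3(2H)-one
Product: 5 4-hydroxy-6-methoxy-2,2-dimethylbenzofuran-3(2H)-one
Conditions: MeI (1.0 equiv), K2CO3 (1.0 equiv), acetone, rt
Reagents that add atoms: iodomethane, CI
Why: Williamson O-methylation with one equivalent of base and electrophile. The C6 hydroxyl, para to the carbonyl, is the more acidic and unhindered phenol, whereas the C4 hydroxyl is peri to the carbonyl, hydrogen-bonded to it and shielded, and should stay free.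

Step 4
Reactants: 5 4-hydroxy-6-methoxy-2,2-dimethylbenzofuran-3(2H)-one
Product: 6 4-[(tert-butyldimethylsilyl)oxy]-6-methoxy-2,2-dimethylbenzofuran-3(2H)-one
Conditions: TBSCl, imidazole, DMF, rt
Reagents that add atoms: tert-butyldimethylsilyl chloride, CC(C)(C)[Si](C)(C)Cl
Why: Silylation of the remaining phenol. The aryl silyl ether is inert to Me3SiCHN2, hydride and amine bases, should tolerate BF3·OEt2 at low temperature, and keeps the phenol from being O-methylated or from binding the Lewis acid in step 5.

Step 5
Reactants: 6 4-[(tert-butyldimethylsilyl)oxy]-6-methoxy-2,2-dimethylbenzofuran-3(2H)-one; 7 trimethylsilyldiazomethane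
Product: 10 5-[(tert-butyldimethylsilyl)oxy]-7-methoxy-2,2-dimethylchroman-3-one, via diazonium alkoxide adduct 8 (not isolated), via C4-silylated chromanone 9 (not isolated)
Conditions: Me3SiCHN2 (1.5 equiv, hexanes), BF3·OEt2 (1.2 equiv), CH2Cl2, −78 to −20 °C; then 1 M HCl, THF, 0 °C
Reagents that add atoms: none
Why: Proposed new method: BF3 binds the carbonyl oxygen of 6, the nucleophilic diazo carbon of 7 adds to C3 to give adduct 8, and a ring bond anti to the departing N2 shifts to the former diazo carbon, which is thereby inserted as C4 with formation of C4–C4a and C3–C4; the closest known reaction type is the Lewis-acid-promoted one-carbon ring expansion of 1-indanones to 2-tetralones and of other benzo-fused cyclic ketones with Me3SiCHN2, which has not been shown on a 2,2-disubstituted, 4,6-dioxygenated benzofuran-3-one. The six-membered ring is thus closed by enlargement of the five-membered ketone through a 1,2-shift and not by a cyclisation. The aryl carbon (the future C4a) is expected to migrate, because it carries oxygen at both ortho positions and at the para position and can bridge in a phenonium-like transition state. The one selectivity that is needed is that the reaction stops after a single insertion: the first product is the α-silyl ketone 9, whose carbonyl lies between the quaternary C2 and the silylated C4 and is far more hindered than that of 6. Which bond migrates is not critical, since migration of the quaternary carbon would merely place the carbonyl at C4, and steps 6 and 7 would lead to the same C3=C4 alkene because C2 has no hydrogen. The stereocentres of 8 and the C4 stereocentre of 9 are uncontrolled and transient and vanish when the benzylic C–Si bond is cleaved by dilute acid on work-up to give 10. The main doubt is whether addition to the hindered, donor-deactivated carbonyl is fast enough at a temperature at which the aryl silyl ether and the diazo reagent survive the Lewis acid.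

Step 6
Reactants: 10 5-[(tert-butyldimethylsilyl)oxy]-7-methoxy-2,2-dimethylchroman-3-one
Product: 11 5-[(tert-butyldimethylsilyl)oxy]-7-methoxy-2,2-dimethylchroman-3-ol (racemic)
Conditions: NaBH4, EtOH/THF, 0 °C
Reagents that add atoms: none
Why: Borohydride reduction of the unconjugated, enolisable and air-sensitive ketone, carried out without delay. The new C3 stereocentre is racemic and is destroyed in step 7, so no control is needed.

Step 7
Reactants: 11 5-[(tert-butyldimethylsilyl)oxy]-7-methoxy-2,2-dimethylchroman-3-ol (racemic)
Product: 13 tert-butyl[(7-methoxy-2,2-dimethyl-2H-chromen-5-yl)oxy]dimethylsilane, via chroman-3-yl mesylate 12 (not isolated)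
Conditions: MsCl, Et3N, CH2Cl2, 0 °C; then DBU, PhMe, 90 °C
Reagents that add atoms: none
Why: Sulfonylation followed by base-induced E2 elimination. The only β-hydrogens are the benzylic ones on C4 (C2 is quaternary), so the C3=C4 alkene is the only possible product, and substitution at the neopentyl-type C3 is disfavoured. A base-mediated dehydration avoids a cation next to the quaternary centre.

Step 8
Reactants: 13 tert-butyl[(7-methoxy-2,2-dimethyl-2H-chromen-5-yl)oxy]dimethylsilane
Product: 14 7-methoxy-2,2-dimethyl-2H-chromen-5-ol
Conditions: Bu4NF, AcOH, THF, 0 °C
Reagents that add atoms: none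
Why: Fluoride-induced cleavage of the aryl silyl ether, buffered with acetic acid so that the electron-rich, air-sensitive phenoxide is protonated at once.

Step 9
Reactants: 14 7-methoxy-2,2-dimethyl-2H-chromen-5-ol
Product: 16 5-hydroxy-7-methoxy-2,2-dimethyl-2H-chromene-6-carbaldehyde, via 6-hydroxymethyl chromenol 15 (not isolated)
Conditions: MgCl2, Et3N, (CH2O)n, MeCN, reflux; dilute aq. HCl at 0 °C
Reagents that add atoms: paraformaldehyde (as formaldehyde), C=O
Why: Magnesium-mediated ortho-formylation of a phenol: the magnesium phenoxide delivers formaldehyde to the free ortho carbon through a six-membered chelate to give 15, whose magnesium alkoxide passes hydride to a second formaldehyde (Oppenauer-type). C6 is the only hydrogen-bearing position ortho to the C5 hydroxyl, so C8 is not touched, and the basic medium spares the chromene.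

Step 10
Reactants: 16 5-hydroxy-7-methoxy-2,2-dimethyl-2H-chromene-6-carbaldehyde
Product: 17 7-methoxy-5-(methoxymethoxy)-2,2-dimethyl-2H-chromene-6-carbaldehyde
Conditions: MOMCl, iPr2NEt, CH2Cl2, 0 °C to rt
Reagents that add atoms: chloromethyl methyl ether, COCCl
Why: O-Alkylation of the hydrogen-bonded phenol to an acetal. A phenoxide ortho to the aldehyde would deactivate it in step 11 and would let the aldol product close to a cyclic hemiketal or lose water.

Step 11
Reactants: 17 7-methoxy-5-(methoxymethoxy)-2,2-dimethyl-2H-chromene-6-carbaldehyde; 18 acetophenone
Product: 20 3-hydroxy-3-[7-methoxy-5-(methoxymethoxy)-2,2-dimethyl-2H-chromen-6-yl]-1-phenylpropan-1-one (racemic), via lithium 1-phenylethenolate 19 (not isolated)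
Conditions: 18, LiN(SiMe3)2, THF, −78 °C; then 17, −78 °C; AcOH quench at −78 °C
Reagents that add atoms: none
Why: Directed aldol addition. The ketone is converted fully into enolate 19 before the non-enolisable aldehyde is added, so only one cross product can form, and the cold acidic quench keeps the electron-rich benzylic aldolate from retro-aldol cleavage or dehydration. The carbinol stereocentre is racemic and is removed in step 12.

Step 12
Reactants: 20 3-hydroxy-3-[7-methoxy-5-(methoxymethoxy)-2,2-dimethyl-2H-chromen-6-yl]-1-phenylpropan-1-one (racemic)
Product: 21 1-[7-methoxy-5-(methoxymethoxy)-2,2-dimethyl-2H-chromen-6-yl]-3-phenylpropane-1,3-dione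
Conditions: IBX, DMSO, rt
Reagents that add atoms: none
Why: Oxidation of a β-hydroxy ketone to the β-diketone with IBX, which does not go on to oxidise the 1,3-dicarbonyl product. The acetal, the aryl ethers and the alkene (C2 has no allylic hydrogen) should be left untouched.

Step 13
Reactants: 21 1-[7-methoxy-5-(methoxymethoxy)-2,2-dimethyl-2H-chromen-6-yl]-3-phenylpropane-1,3-dione
Product: 22 1-(5-hydroxy-7-methoxy-2,2-dimethyl-2H-chromen-6-yl)-3-phenylpropane-1,3-dione (CNP0331858.0)
Conditions: 2 M aq. HCl, MeOH/THF, rt
Reagents that add atoms: none
Why: Acid-catalysed acetal exchange with methanol. A methoxymethyl ether ortho to an aryl ketone is cleaved readily because the freed hydroxyl is hydrogen-bonded to the C6 carbonyl, so conditions mild enough to spare the C3=C4 bond and to avoid cyclodehydration of the o-hydroxyaryl diketone should suffice.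

## Compound list

1 | phloroglucinol (benzene-1,3,5-triol) | Oc1cc(O)cc(O)c1 | starting material
2 | 2-bromo-2-methylpropanoyl bromide | CC(C)(Br)C(=O)Br | starting material
3 | 2-bromo-2-methyl-1-(2,4,6-trihydroxyphenyl)propan-1-one | CC(C)(Br)C(=O)c1c(O)cc(O)cc1O | intermediate
4 | 4,6-dihydroxy-2,2-dimethylbenzofuran-3(2H)-one | CC1(C)Oc2cc(O)cc(O)c2C1=O | intermediate
5 | 4-hydroxy-6-methoxy-2,2-dimethylbenzofuran-3(2H)-one | COc1cc(O)c2C(=O)C(C)(C)Oc2c1 | intermediate
6 | 4-[(tert-butyldimethylsilyl)oxy]-6-methoxy-2,2-dimethylbenzofuran-3(2H)-one | COc1cc(O[Si](C)(C)C(C)(C)C)c2C(=O)C(C)(C)Oc2c1 | intermediate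
7 | trimethylsilyldiazomethane | C[Si](C)(C)C=[N+]=[N-] | starting material
8 | {[4-[(tert-butyldimethylsilyl)oxy]-3-[diazonio(trimethylsilyl)methyl]-6-methoxy-2,2-dimethyl-2,3-dihydrobenzofuran-3-yl]oxy}trifluoroborate (zwitterion, mixture of diastereomers, formed in the flask) | COc1cc(O[Si](C)(C)C(C)(C)C)c2c(c1)OC(C)(C)C2(O[B-](F)(F)F)C([N+]#N)[Si](C)(C)C | intermediate
9 | 5-[(tert-butyldimethylsilyl)oxy]-7-methoxy-2,2-dimethyl-4-(trimethylsilyl)chroman-3-one (racemic, formed in the flask) | COc1cc(O[Si](C)(C)C(C)(C)C)c2C([Si](C)(C)C)C(=O)C(C)(C)Oc2c1 | intermediate
10 | 5-[(tert-butyldimethylsilyl)oxy]-7-methoxy-2,2-dimethylchroman-3-one | COc1cc(O[Si](C)(C)C(C)(C)C)c2CC(=O)C(C)(C)Oc2c1 | intermediate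
11 | 5-[(tert-butyldimethylsilyl)oxy]-7-methoxy-2,2-dimethylchroman-3-ol (racemic) | COc1cc(O[Si](C)(C)C(C)(C)C)c2CC(O)C(C)(C)Oc2c1 | intermediate
12 | 5-[(tert-butyldimethylsilyl)oxy]-7-methoxy-2,2-dimethylchroman-3-yl methanesulfonate (racemic, formed in the flask) | COc1cc(O[Si](C)(C)C(C)(C)C)c2CC(OS(C)(=O)=O)C(C)(C)Oc2c1 | intermediate
13 | tert-butyl[(7-methoxy-2,2-dimethyl-2H-chromen-5-yl)oxy]dimethylsilane | COc1cc(O[Si](C)(C)C(C)(C)C)c2C=CC(C)(C)Oc2c1 | intermediate
14 | 7-methoxy-2,2-dimethyl-2H-chromen-5-ol | COc1cc(O)c2C=CC(C)(C)Oc2c1 | intermediate
15 | 6-(hydroxymethyl)-7-methoxy-2,2-dimethyl-2H-chromen-5-ol (formed in the flask as its magnesium salt) | COc1cc2OC(C)(C)C=Cc2c(O)c1CO | intermediate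
16 | 5-hydroxy-7-methoxy-2,2-dimethyl-2H-chromene-6-carbaldehyde | COc1cc2OC(C)(C)C=Cc2c(O)c1C=O | intermediate
17 | 7-methoxy-5-(methoxymethoxy)-2,2-dimethyl-2H-chromene-6-carbaldehyde | COCOc1c(C=O)c(OC)cc2OC(C)(C)C=Cc12 | intermediate
18 | acetophenone | CC(=O)c1ccccc1 | starting material
19 | lithium 1-phenylethen-1-olate (formed in the flask) | [Li+].[O-]C(=C)c1ccccc1 | intermediate
20 | 3-hydroxy-3-[7-methoxy-5-(methoxymethoxy)-2,2-dimethyl-2H-chromen-6-yl]-1-phenylpropan-1-one (racemic) | COCOc1c(C(O)CC(=O)c3ccccc3)c(OC)cc2OC(C)(C)C=Cc12 | intermediate
21 | 1-[7-methoxy-5-(methoxymethoxy)-2,2-dimethyl-2H-chromen-6-yl]-3-phenylpropane-1,3-dione | COCOc1c(C(=O)CC(=O)c3ccccc3)c(OC)cc2OC(C)(C)C=Cc12 | intermediate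
22 | 1-(5-hydroxy-7-methoxy-2,2-dimethyl-2H-chromen-6-yl)-3-phenylpropane-1,3-dione (CNP0331858.0) | COc1cc2c(c(O)c1C(=O)CC(=O)c1ccccc1)C=CC(C)(C)O2 | target

Total step count: 13 steps. Longest linear sequence: 13 steps, from phloroglucinol 1 to 22.

## Steps least certain to work

**Step 5 (key step, proposed new method).**
- What may go wrong: the diazo carbon may fail to add to the hindered, donor-deactivated carbonyl before the Lewis acid consumes the reagent, so that 6 is recovered. The aryl silyl ether may be cleaved by the Lewis acid and the phenol then O-methylated. A second carbon may be inserted if the α-silyl group is lost early.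
- Fallback with known chemistry, setting out from 1 and coming back to the route at 14, so that steps 1 to 8 are replaced: Friedel–Crafts acylation and oxa-Michael closure of 1 with 3-methylbut-2-enoic acid in MeSO3H/P2O5 at 70 °C should give 5,7-dihydroxy-2,2-dimethylchroman-4-one F1. Methylation of its unchelated C7 hydroxyl (MeI, K2CO3, acetone) should give 5-hydroxy-7-methoxy-2,2-dimethylchroman-4-one F2. Reduction with LiAlH4 in THF should give racemic 7-methoxy-2,2-dimethylchromane-4,5-diol F3, whose electron-rich benzylic alcohol should lose water with catalytic TsOH in warm toluene to give 14.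

**Step 3.**
- What may go wrong: loss of site selectivity or double alkylation, because the hydrogen bond of the peri hydroxyl to a five-membered ring ketone is weak and both phenols are vinylogous acids.
- Fallback, setting out from 4 and coming back at 5: exhaustive methylation (excess MeI, K2CO3, DMF) should give 4,6-dimethoxy-2,2-dimethylbenzofuran-3(2H)-one F4. BCl3 in CH2Cl2 at −78 to 0 °C should then cleave only the methyl ether peri to the carbonyl through a boron chelate, which gives 5.

**Step 7.**
- What may go wrong: slow elimination at the secondary mesylate next to the quaternary carbon, with desilylation or decomposition on prolonged heating with the amidine base.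
- Fallback, setting out from 10 and coming back at 13, so that steps 6 and 7 are replaced: enolisation, which is possible only towards C4, with KN(SiMe3)2 and trapping with PhNTf2 in THF at −78 °C should give 5-[(tert-butyldimethylsilyl)oxy]-7-methoxy-2,2-dimethyl-2H-chromen-3-yl trifluoromethanesulfonate F5. Reduction of the C–O bond with Pd(OAc)2, PPh3, HCO2H and Et3N in DMF at 60 °C should give 13.

**Step 11.**
- What may go wrong: reversal of the aldol addition, since the aldehyde is stabilised by three donor oxygens and flanked by two ortho substituents, and loss of water from the electron-rich benzylic alcohol during work-up or chromatography.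
- Fallback, setting out from 17 and coming back at 21, so that steps 11 and 12 are replaced: irreversible addition of lithium phenylacetylide (phenylacetylene, n-BuLi, THF, −78 °C) should give racemic 1-[7-methoxy-5-(methoxymethoxy)-2,2-dimethyl-2H-chromen-6-yl]-3-phenylprop-2-yn-1-ol F6. MnO2 in CH2Cl2 should oxidise it to 1-[7-methoxy-5-(methoxymethoxy)-2,2-dimethyl-2H-chromen-6-yl]-3-phenylprop-2-yn-1-one F7. Conjugate addition of pyrrolidine in EtOH should give (E)-1-[7-methoxy-5-(methoxymethoxy)-2,2-dimethyl-2H-chromen-6-yl]-3-phenyl-3-(pyrrolidin-1-yl)prop-2-en-1-one F8, and hydrolysis with aqueous AcOH in THF should give 21.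

**Step 13.**
- What may go wrong: acid-promoted side reactions may outrun acetal cleavage, namely cyclodehydration of the freed o-hydroxyaryl diketone to a flavone and protonation of the C3=C4 bond.
- Fallback without acid and without a protecting group, setting out from 16 and coming back at 22, so that steps 10 to 13 are replaced: MeMgBr (3 equiv) in THF at 0 °C should give racemic 6-(1-hydroxyethyl)-7-methoxy-2,2-dimethyl-2H-chromen-5-ol F9. MnO2 in CH2Cl2 should oxidise it to 1-(5-hydroxy-7-methoxy-2,2-dimethyl-2H-chromen-6-yl)ethan-1-one F10. Benzoyl chloride in pyridine should give 6-acetyl-7-methoxy-2,2-dimethyl-2H-chromen-5-yl benzoate F11. A Baker–Venkataraman acyl shift (KOH, pyridine, 50 °C, then AcOH at 0 °C) should move the benzoyl group from oxygen to the acetyl carbon and give 22.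

## Further compounds

F1 | step 5 | 5,7-dihydroxy-2,2-dimethylchroman-4-one | CC1(C)CC(=O)c2c(O)cc(O)cc2O1
F2 | step 5 | 5-hydroxy-7-methoxy-2,2-dimethylchroman-4-one | COc1cc(O)c2C(=O)CC(C)(C)Oc2c1
F3 | step 5 | 7-methoxy-2,2-dimethylchromane-4,5-diol (racemic) | COc1cc(O)c2C(O)CC(C)(C)Oc2c1
F4 | step 3 | 4,6-dimethoxy-2,2-dimethylbenzofuran-3(2H)-one | COc1cc(OC)c2C(=O)C(C)(C)Oc2c1
F5 | step 7 | 5-[(tert-butyldimethylsilyl)oxy]-7-methoxy-2,2-dimethyl-2H-chromen-3-yl trifluoromethanesulfonate | COc1cc(O[Si](C)(C)C(C)(C)C)c2C=C(OS(=O)(=O)C(F)(F)F)C(C)(C)Oc2c1
F6 | step 11 | 1-[7-methoxy-5-(methoxymethoxy)-2,2-dimethyl-2H-chromen-6-yl]-3-phenylprop-2-yn-1-ol (racemic) | COCOc1c(C(O)C#Cc3ccccc3)c(OC)cc2OC(C)(C)C=Cc12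
F7 | step 11 | 1-[7-methoxy-5-(methoxymethoxy)-2,2-dimethyl-2H-chromen-6-yl]-3-phenylprop-2-yn-1-one | COCOc1c(C(=O)C#Cc3ccccc3)c(OC)cc2OC(C)(C)C=Cc12
F8 | step 11 | (E)-1-[7-methoxy-5-(methoxymethoxy)-2,2-dimethyl-2H-chromen-6-yl]-3-phenyl-3-(pyrrolidin-1-yl)prop-2-en-1-one | COCOc1c(C(=O)/C=C(/N3CCCC3)c3ccccc3)c(OC)cc2OC(C)(C)C=Cc12
F9 | step 13 | 6-(1-hydroxyethyl)-7-methoxy-2,2-dimethyl-2H-chromen-5-ol (racemic) | COc1cc2OC(C)(C)C=Cc2c(O)c1C(C)O
F10 | step 13 | 1-(5-hydroxy-7-methoxy-2,2-dimethyl-2H-chromen-6-yl)ethan-1-one | COc1cc2OC(C)(C)C=Cc2c(O)c1C(C)=O
F11 | step 13 | 6-acetyl-7-methoxy-2,2-dimethyl-2H-chromen-5-yl benzoate | COc1cc2OC(C)(C)C=Cc2c(OC(=O)c3ccccc3)c1C(C)=O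
A1 | alternative 1 | 3-[7-methoxy-5-(methoxymethoxy)-2,2-dimethyl-2H-chromen-6-yl]-5-phenylisoxazole | COCOc1c(-c3cc(-c4ccccc4)on3)c(OC)cc2OC(C)(C)C=Cc12
A2 | alternative 1 | (E)-7-methoxy-5-(methoxymethoxy)-2,2-dimethyl-2H-chromene-6-carbaldehyde oxime | COCOc1c(/C=N/O)c(OC)cc2OC(C)(C)C=Cc12
A3 | alternative 1 | 7-methoxy-5-(methoxymethoxy)-2,2-dimethyl-2H-chromene-6-carbonitrile oxide | COCOc1c(C#[N+][O-])c(OC)cc2OC(C)(C)C=Cc12
A4 | alternative 1 | phenylacetylene (ethynylbenzene) | C#Cc1ccccc1
A5 | alternative 2 | 7-methoxy-2,2-dimethyl-2H-chromen-5-ol (identical with 14) | COc1cc(O)c2C=CC(C)(C)Oc2c1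
A6 | alternative 2 | 2,6-dihydroxy-4-methoxybenzaldehyde | COc1cc(O)c(C=O)c(O)c1
A7 | alternative 2 | (2-methylprop-1-en-1-yl)boronic acid | CC(C)=CB(O)O
A8 | alternative 3 | 1-[7-methoxy-5-(methoxymethoxy)-2,2-dimethyl-2H-chromen-6-yl]-3-phenylpropane-1,3-dione (identical with 21) | COCOc1c(C(=O)CC(=O)c3ccccc3)c(OC)cc2OC(C)(C)C=Cc12
A9 | alternative 3 | 6-iodo-7-methoxy-5-(methoxymethoxy)-2,2-dimethyl-2H-chromene | COCOc1c(I)c(OC)cc2OC(C)(C)C=Cc12
A10 | alternative 3 | carbon monoxide | [C-]#[O+]
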